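**Retrosynthetic overview** (target numbering: C1 lactone C=O, C3 CH–OO, C4 C(Me)–O, C6 C(Me)(alkyl)–OO)
- The 1,2-dioxane is closed last: O–C3 bond by intramolecular oxa-Michael addition of a C6 tertiary hydroperoxide to an (R)-γ,γ-disubstituted butenolide, which fixes C3 cis to C4.
- C6–OO comes from cobalt-mediated hydroperoxysilylation of a C6=C7 trisubstituted alkene, itself made by cross-metathesis of a methallyl butenolide with 13-phenyltridec-1-ene.
- The methallyl group comes from a methyl ketone (methylenation), and the ketone from a secondary nitro group (Nef).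
- Key C4–C5 bond: the vinylogous dienolate of α-angelica lactone (γ-carbon nucleophile) adds to 2-nitropropene, an acetonyl-cation (ketone α-cation) equivalent, under chiral amine–thiourea catalysis; this creates the C4 quaternary stereocentre.
- Ring order: the lactone ring is carried from α-angelica lactone throughout; the peroxide ring is formed in the final step. C6 is not controlled (about 1:1) and the target epimer is isolated by chromatography at the end.

In step 2 whichever pseudo-enantiomer of the thiourea delivers the (R)-configured quaternary centre is taken; the sense is checked in the first run.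

**Step 1**
Reactants: 1 2-nitropropan-1-ol
Product: 3 2-nitroprop-1-ene, via 2-nitropropyl hydrogen phthalate 2 (not isolated)
Conditions: phthalic anhydride (1.3 equiv), neat, 150 → 180 °C, 110 mmHg, product distilled out and used fresh
Reagents that add atoms: none
Why: Acylation of the alcohol by the anhydride gives the half-ester, whose E1cB-type elimination (β-nitro ester) releases the volatile nitroalkene, which distils as it forms and so escapes polymerisation.

**Step 2**
Reactants: 4 α-angelica lactone (5-methylfuran-2(3H)-one); 3 2-nitroprop-1-ene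
Product: 5 (5R)-5-methyl-5-(2-nitropropyl)furan-2(5H)-one (both epimers at the nitro-bearing carbon)
Conditions: 4 (1.5 equiv), 3 added over 6 h, 9-amino-9-deoxy-epi-quinine or 9-amino-9-deoxy-epi-quinidine 3,5-bis(trifluoromethyl)phenyl thiourea (10 mol %, pseudo-enantiomer giving 5R), toluene, −40 °C
Reagents that add atoms: none
Why: Proposed new method: the quinuclidine nitrogen deprotonates 4 to an ammonium-paired 2-oxidofuran dienolate while the thiourea hydrogen-bonds the nitro group of 3, and the γ-carbon of the dienolate adds from one face to the unsubstituted β-carbon of 3, so that the butenolide γ-carbon is joined to the future α-carbon of a methyl ketone (3 acting as an acetonyl-cation equivalent) and the quaternary centre is set as 5R by the catalyst; the closest known reaction is the amine–thiourea-catalysed direct vinylogous Michael addition of α-angelica lactone to β-substituted nitroalkenes, which gives γ,γ-disubstituted butenolides in high ee.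

**Step 3**
Reactants: 5 (5R)-5-methyl-5-(2-nitropropyl)furan-2(5H)-one
Product: 8 (5R)-5-methyl-5-(2-oxopropyl)furan-2(5H)-one, via oxime 6 (not isolated), via NH-imine 7 (not isolated)
Conditions: TiCl3 (4.5 equiv, aq HCl solution), DME, 25 °C, 24 h
Reagents that add atoms: water, SMILES O
Why: Reductive Nef reaction (McMurry): trivalent titanium takes the nitro group through the oxime to the N–H imine, which hydrolyses to the methyl ketone under acidic, non-basic conditions that leave the butenolide and the adjacent quaternary centre untouched and avoid base-triggered intramolecular Michael closure.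

**Step 4**
Reactants: 8 (5R)-5-methyl-5-(2-oxopropyl)furan-2(5H)-one
Product: 9 (5R)-5-methyl-5-(2-methylprop-2-en-1-yl)furan-2(5H)-one
Conditions: Zn, CH2Br2, TiCl4 (pre-formed reagent), THF–CH2Cl2, 0 → 25 °C
Reagents that add atoms: dibromomethane, SMILES BrCBr
Why: Takai–Lombardo methylenation: the non-basic gem-dimetallic methylene reagent olefinates the ketone selectively over the lactone carbonyl and cannot enolise the β-acyloxy ketone, so neither elimination of the lactone oxygen nor attack on the butenolide occurs.

**Step 5**
Reactants: 10 11-bromoundec-1-ene; 11 2-phenylethylmagnesium chloride (commercial THF solution)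
Product: 12 13-phenyltridec-1-ene
Conditions: 11 (1.2 equiv), Li2CuCl4 (3 mol %), THF, −10 → 25 °C
Reagents that add atoms: none
Why: Kochi copper-catalysed sp3–sp3 cross-coupling of an alkyl Grignard reagent with a primary alkyl bromide, which tolerates the terminal alkene.

**Step 6**
Reactants: 9 (5R)-5-methyl-5-(2-methylprop-2-en-1-yl)furan-2(5H)-one; 12 13-phenyltridec-1-ene
Product: 13 (5R)-5-methyl-5-(2-methyl-14-phenyltetradec-2-en-1-yl)furan-2(5H)-one (E/Z mixture)
Conditions: 12 (3 equiv), second-generation Hoveyda–Grubbs catalyst RuCl2(H2IMes)(=CH-C6H4-2-O-i-Pr) (5 mol %), CH2Cl2, 40 °C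
Reagents that add atoms: none
Why: Olefin cross-metathesis of the 1,1-disubstituted alkene with an excess of the terminal alkene gives the trisubstituted C2′=C3′ alkene with loss of ethene, the electron-poor endocyclic butenolide alkene being inert to the ruthenium carbene, and the E/Z ratio is irrelevant because the alkene is consumed in the next step.

**Step 7**
Reactants: 13 (5R)-5-methyl-5-(2-methyl-14-phenyltetradec-2-en-1-yl)furan-2(5H)-one
Product: 14 (5R)-5-methyl-5-[2-methyl-14-phenyl-2-(triethylsilylperoxy)tetradecyl]furan-2(5H)-one (about 1:1 epimers at C2′)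
Conditions: Co(thd)2 [bis(2,2,6,6-tetramethylheptane-3,5-dionato)cobalt] (10 mol %), Et3SiH (3 equiv), O2 (1 atm), ClCH2CH2Cl, 25 °C
Reagents that add atoms: dioxygen, SMILES O=O; triethylsilane, SMILES CC[SiH](CC)CC
Why: Mukaiyama–Isayama hydroperoxysilylation: hydrogen-atom transfer from a cobalt hydride to the electron-rich trisubstituted alkene gives the tertiary C2′ radical (Markovnikov), which captures O2 and is silylated while the electron-poor butenolide is untouched; the radical is planar and remote from C5, so the peroxide-bearing carbon forms as a roughly 1:1 pair of epimers, one of which has the configuration of the target.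

**Step 8**
Reactants: 14 (5R)-5-methyl-5-[2-methyl-14-phenyl-2-(triethylsilylperoxy)tetradecyl]furan-2(5H)-one
Product: 16 plakortolide K [(3S,4aR,7aR)-3,4a-dimethyl-3-(12-phenyldodecyl)tetrahydro-3H-furo[3,2-c][1,2]dioxin-6(4H)-one], via hydroperoxide 15 (not isolated)
Conditions: HCl (cat.), MeOH, 0 °C; then Et2NH (0.3 equiv), CF3CH2OH, 25 °C; silica chromatography
Reagents that add atoms: none
Why: Acidic methanolysis frees the tertiary hydroperoxide and amine-catalysed 6-exo-trig intramolecular oxa-Michael addition to the butenolide closes the 1,2-dioxane from the lactone face that carries the tether, so C7a is set cis to C4a (7aR from 4aR), and the diastereomer epimeric at C3 that arises from the other half of 14 is separated here by chromatography.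

**Compound list**
1 | 2-nitropropan-1-ol (racemic) | CC(CO)[N+](=O)[O-] | starting material
2 | 2-nitropropyl hydrogen phthalate (not isolated) | CC(COC(=O)c1ccccc1C(=O)O)[N+](=O)[O-] | intermediate
3 | 2-nitroprop-1-ene | CC(=C)[N+](=O)[O-] | intermediate
4 | α-angelica lactone, 5-methylfuran-2(3H)-one | CC1=CCC(=O)O1 | starting material
5 | (5R)-5-methyl-5-(2-nitropropyl)furan-2(5H)-one, both epimers at the nitro carbon | CC([N+](=O)[O-])C[C@@]1(C)OC(=O)C=C1 | intermediate
6 | (5R)-5-[2-(hydroxyimino)propyl]-5-methylfuran-2(5H)-one (oxime, not isolated) | CC(=NO)C[C@@]1(C)OC(=O)C=C1 | intermediate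
7 | (5R)-5-(2-iminopropyl)-5-methylfuran-2(5H)-one (N–H imine, not isolated) | CC(=N)C[C@@]1(C)OC(=O)C=C1 | intermediate
8 | (5R)-5-methyl-5-(2-oxopropyl)furan-2(5H)-one | CC(=O)C[C@@]1(C)OC(=O)C=C1 | intermediate
9 | (5R)-5-methyl-5-(2-methylprop-2-en-1-yl)furan-2(5H)-one | CC(=C)C[C@@]1(C)OC(=O)C=C1 | intermediate
10 | 11-bromoundec-1-ene | C=CCCCCCCCCCBr | starting material
11 | 2-phenylethylmagnesium chloride | Cl[Mg]CCc1ccccc1 | starting material
12 | 13-phenyltridec-1-ene | C=CCCCCCCCCCCCc1ccccc1 | intermediate
13 | (5R)-5-methyl-5-(2-methyl-14-phenyltetradec-2-en-1-yl)furan-2(5H)-one, E/Z mixture | CC(=CCCCCCCCCCCCc1ccccc1)C[C@@]2(C)OC(=O)C=C2 | intermediate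
14 | (5R)-5-methyl-5-[2-methyl-14-phenyl-2-(triethylsilylperoxy)tetradecyl]furan-2(5H)-one, about 1:1 epimers at C2′ | CC(CCCCCCCCCCCCc1ccccc1)(OO[Si](CC)(CC)CC)C[C@@]2(C)OC(=O)C=C2 | intermediate
15 | (5R)-5-(2-hydroperoxy-2-methyl-14-phenyltetradecyl)-5-methylfuran-2(5H)-one, epimers at C2′ (not isolated) | CC(CCCCCCCCCCCCc1ccccc1)(OO)C[C@@]2(C)OC(=O)C=C2 | intermediate
16 | plakortolide K, (3S,4aR,7aR)-3,4a-dimethyl-3-(12-phenyldodecyl)tetrahydro-3H-furo[3,2-c][1,2]dioxin-6(4H)-one | C[C@]1(CCCCCCCCCCCCc2ccccc2)C[C@@]2(C)OC(=O)C[C@H]2OO1 | target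

**Totals**
Total step count: 8. Longest linear sequence: 7 (steps 1, 2, 3, 4, 6, 7, 8, from 2-nitropropan-1-ol).

**Three steps most likely to fail**

Step 2. The risks are the enantioselectivity with a β-unsubstituted nitroalkene and amine-induced oligomerisation of 3. The fallback replaces catalyst control by chiral-pool control; it sets out from 3 and comes back at 5. (S)-Lactic acid and pivalaldehyde (TsOH, pentane, water removal) give (2S,5S)-2-tert-butyl-5-methyl-1,3-dioxolan-4-one F1. Deprotonation with LiN(i-Pr)2 (THF, −78 °C) and addition to 3 on the face away from the tert-butyl group gives, after an acetic acid quench, (2S,5R)-2-tert-butyl-5-methyl-5-(2-nitropropyl)-1,3-dioxolan-4-one F2. Reduction with i-Bu2AlH (CH2Cl2, −78 °C) and dilute acid gives (2R)-2-hydroxy-2-methyl-4-nitropentanal F3 with loss of pivalaldehyde. Ph3P=C=C=O (toluene, 80 °C) then acylates the tertiary hydroxyl and closes the butenolide by intramolecular Wittig reaction, returning 5 with the same 5R configuration.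

Step 6. The 1,1-disubstituted alkene of 9 sits next to a neopentyl-type centre and may metathesise sluggishly. The fallback brings the chain in as a carbon nucleophile instead; it sets out from 8 and comes back at 15, bypassing steps 4, 6 and 7. 1-Bromo-12-phenyldodecane F4 (from 11 and 1,10-dibromodecane, Li2CuCl4 cat.) is converted with Mg into 12-phenyldodecylmagnesium bromide F5. In the presence of CeCl3 at −78 °C this adds to the ketone of 8, which is far more electrophilic than the lactone, to give (5R)-5-(2-hydroxy-2-methyl-14-phenyltetradecyl)-5-methylfuran-2(5H)-one F6. H2O2 (50%) with catalytic H2SO4 at 0 °C exchanges OH for OOH through the tertiary cation and gives 15 (both epimers, as in the main route), which is cyclised as in the second half of step 8.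

Step 7. Hydrogen-atom transfer to the hindered alkene may be slow, or the butenolide may be reduced. The fallback is a polar instead of a radical peroxidation; it sets out from 13 and comes back at 15. Hg(OAc)2 and H2O2 in THF add across the trisubstituted alkene in the Markovnikov sense (the electron-poor butenolide does not react with the mercury electrophile) to give (5R)-5-[3-(acetoxymercurio)-2-hydroperoxy-2-methyl-14-phenyltetradecyl]-5-methylfuran-2(5H)-one F7. NaBH4 in aqueous NaOH at 0 °C replaces mercury by hydrogen and gives 15 (both epimers at the peroxide carbon), which rejoins step 8 at the cyclisation stage.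

**Further compounds**
F1 | step 2 | (2S,5S)-2-tert-butyl-5-methyl-1,3-dioxolan-4-one | C[C@@H]1O[C@H](C(C)(C)C)OC1=O
F2 | step 2 | (2S,5R)-2-tert-butyl-5-methyl-5-(2-nitropropyl)-1,3-dioxolan-4-one | C[C@]1(CC(C)[N+](=O)[O-])O[C@H](C(C)(C)C)OC1=O
F3 | step 2 | (2R)-2-hydroxy-2-methyl-4-nitropentanal | CC([N+](=O)[O-])C[C@@](C)(O)C=O
F4 | step 6 | 1-bromo-12-phenyldodecane | BrCCCCCCCCCCCCc1ccccc1
F5 | step 6 | 12-phenyldodecylmagnesium bromide | Br[Mg]CCCCCCCCCCCCc1ccccc1
F6 | step 6 | (5R)-5-(2-hydroxy-2-methyl-14-phenyltetradecyl)-5-methylfuran-2(5H)-one | CC(O)(CCCCCCCCCCCCc1ccccc1)C[C@@]2(C)OC(=O)C=C2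
F7 | step 7 | (5R)-5-[3-(acetoxymercurio)-2-hydroperoxy-2-methyl-14-phenyltetradecyl]-5-methylfuran-2(5H)-one | CC(=O)O[Hg]C(CCCCCCCCCCCc1ccccc1)C(C)(OO)C[C@@]2(C)OC(=O)C=C2
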